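## The problem

Compound 25 is a fully substituted cyclobutane. With the ring numbered C1, C2 (carboxyl-bearing), C3 (aryl, next to C2) and C4 (aryl, next to C1), both carboxyls are esterified through the secondary hydroxyl of (R)-3-(3,4-dihydroxyphenyl)lactic acid, whose own acids are free. The ring is C2-symmetric (1R,2R,3R,4R): the esters are trans to each other and the aryls are trans to each other, yet each ester is cis to the aryl on the adjacent carbon (C1/C4 and C2/C3). This is not the all-trans isomer towards which base would drive the ester-bearing centres. C3 and C4 are benzylic and cannot be epimerised, so they must be set by bond formation, whereas C1 and C2 are α to carbonyls and, once set, must not meet enolising conditions. Only C3 can act as a fixed anchor: it can fix C4 by equilibration (trans) and C2 by delivery of hydrogen to C3 on the face away from the C2 ester, which leaves C1, flanked by a cis aryl and a trans ester, to be decided last. The four catechols oxidise easily, the side-chain stereocentres (α to an ester and bearing an acyloxy group) racemise with base, and the ring carries donor aryls next to acceptor esters; benzyl protection and a neutral final hydrogenolysis answer these points. The key step rests on the unit C4–C1–C(=O)O: the carboxyl carbon on C1 can be seen as extruded from between C1 and C4 of a five-membered ketone, a ring on which C4 is an equilibrating α-aryl centre and the C2/C3 pair can be set on an enone.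

## Retrosynthesis

Ring atoms keep the target numbering (C1–C4) in this section.

**25 from 24.** Ten O–CH2Ph bonds are cut (eight aryl ethers, two esters). Benzyl is chosen over methyl or silyl protection because its removal needs neither Lewis acid nor base next to four epimerisable centres. Compound 24 has the complete skeleton and all six stereocentres but no free phenol or acid. The forward step must spare the two non-benzylic ester links and the strained ring.

**24 from 20 and 23.** The bond cut is the O–C(sp3) bond of the C2 ester, between the carboxylate oxygen and the side-chain carbinol carbon. The neighbouring cut, at the acyl–O bond, would turn the C2 carboxyl into an acyl donor and make the C2 hydrogen acidic exactly where the cis ester/aryl arrangement is least stable. In the chosen cut the acid 20 is only a nucleophile. The price is inversion at the carbinol carbon, so the (S)-alcohol 23 is needed; it comes from the amino acid 21 through the hydroxy acid 22.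

**20 from 19.** The O–C(CH3)3 bond is cut. A tert-butyl ester at C2 is inert to the alkoxide, hydride and amine steps that precede it and falls to acid in the presence of benzyl groups and of the C1 ester.

**19 from 14 and 16.** Two bonds are cut: the ring bond C1–C4 and the acyl–O bond of the C1 ester. In reverse the carboxyl carbon of C1 is re-inserted between C1 and C4, which gives the five-membered α-diazo ketone 14, and the side chain leaves as the alcohol 16. Forward, 14 loses N2, C4 migrates to C1 and the ketene 17 takes up 16 to give the ester enol 18 and then 19. A cut across C1–C2 and C3–C4 (head-to-head dimerisation of two cinnamate units) would need both partners in the Z form and offers no handle on face or orientation. On the cyclopentanone, by contrast, the trans C3/C4 pair is the stable one and the cis C2/C3 pair is a kinetic enone reduction. The forward step must give migration with retention, capture of a ketene by a hindered secondary alcohol, and protonation of C1 on the face away from the C4 aryl.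

**14 from 13 and 12.** The C1=N2 bond is cut; the diazo group is brought in by exchange for a formyl group, so the precursor is the hydroxymethylene ketone 13 and, before it, the ketone 12. Formylation is reversible, so only the methylene α-carbon (C1) can keep the formyl group; the aryl-bearing α-carbon (C4) cannot. The step must not disturb the ester-bearing centre C2.

**12 from 10.** The C3–H and C4–H bonds are cut, which leads to the enone 10. Bringing the C3 aryl in by conjugate addition instead would place it trans to the C2 ester, so hydrogen has to be the group delivered to C3. Compound 10 has a single, stereolabile centre in place of three. The forward reduction must add hydride to C3 anti to the ester and pick one enantiomer of the interconverting pair; the first-formed ketone 11 is then equilibrated at C4 to 12.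

**10 from 8, and 8 from 3 and 7.** The C3=C4 bond is cut by a retro-aldol condensation to the 1,4-diketone 8, and the C1–C2 bond by a retro-alkylation to the β-keto ester 3 and the bromo ketone 7. Each half holds one arene and two or three carbons. The forward steps must give C-alkylation and a ring closure that does not cost the aroyl group by retro-Claisen cleavage.

**Building blocks.** Compound 3 is the two-carbon homologue of acid 1, compound 7 the one-carbon homologue of acid 4 (through 5 and 6), and 16 is the perbenzylated natural hydroxy acid 15.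

## Roads not taken

**Alternative 1:** The cut is at the two C–aryl bonds of the diamide A3, leading back to the trans-diamide A1 and the aryl iodide A2. Forward, Pd(OAc)2 with AgOAc would arylate the methylene hydrogen cis to each directing amide. Each aryl therefore arrives cis to its own carbonyl and the two aryls end up trans, which is exactly the ring configuration of 25, in one operation and from a compound whose two centres come from a classical resolution. This road is about half as long as the chosen one and avoids both an enantioselective enone reduction and a face-selective enol protonation; in step count and in the security of the ring stereochemistry it is the better road. Its weak points lie after the key step. Two hindered quinolinyl amides must be cleaved at centres that sit in the less stable cis arrangement, and the usual N-activation followed by hydroxide or alkoxide invites epimerisation to the all-trans diacid. The second arylation must also take place beside the first aryl, and the silver salt is stoichiometric. Both side chains would then be attached by a twofold Mitsunobu reaction with 23. Against this the chosen plan offers esters throughout, no auxiliary removal, and a first side chain that enters in the ring-forming step.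

**Alternative 2:** The cut is at C1–C4 of the cyclobutene diester A5, leading back to the cyclopropyl diazo ester A4. Forward, Rh2(OAc)4 would generate a carbene whose carbon accepts a migrating ring carbon, expanding three to four. Both carboxyl carbons are in place before the ring forms, neither C1 nor C2 is a stereocentre in the key step, and the two cyclopropane bonds that can migrate are equivalent. The weak points are that cyclopropyl carbenes also fragment to alkene and alkyne, and that a trans-3,4-diaryl cyclobutene with two esters is set up for conrotatory opening to a diene. Above all, A5 must still be reduced: syn hydrogenation gives the cis diester, and equilibration from there leads to the all-trans isomer, not to the one needed. The problem of C1 and C2 is thus postponed and doubled, whereas the chosen plan meets it once, at C1, with C2 already fixed.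

**Alternative 3:** The cut is at C1–C2 of the triester A7, leading back to the acyclic triflate A6. Forward, Cs2CO3 would let the malonate carbon displace the triflate with inversion. The sense of the new C2 centre is reliable, no light is needed, and C1 is not stereogenic at ring closure. The weak points are a four-membered closure at a secondary carbon whose β-hydrogen is benzylic, so elimination to a cinnamate-type alkene is likely to win, and an open-chain precursor with three contiguous stereocentres. One of the two geminal esters must afterwards be removed, and decarboxylation then creates C1 by protonation of an enol. That is the same face problem as in the chosen plan, met at higher temperature and without a side chain attached. The chosen plan builds its three ring centres on a ring, where relay from C3 is dependable.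

Key step: step 9

Conventions: Ar = 3,4-bis(benzyloxy)phenyl. Locants in compound names follow nomenclature rules and differ from the target numbering used above. The sense of induction of the ligated copper hydride on enone 10 cannot be assigned with certainty from simpler enones; one calibration run settles which hand of DTBM-SEGPHOS gives the enantiomer shown.

## Route

Step 1
Reactants: 1 3,4-bis(benzyloxy)benzoic acid
Product: 3 tert-butyl 3-Ar-3-oxopropanoate, via acyl dioxanedione 2 (not isolated)
Conditions: Meldrum's acid, DCC, DMAP, CH2Cl2, 0 °C→rt; then t-BuOH, PhMe, 90 °C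
Reagents that add atoms: 2,2-dimethyl-1,3-dioxane-4,6-dione (Meldrum's acid) CC1(C)OC(=O)CC(=O)O1; tert-butanol CC(C)(C)O
Why: The carbodiimide-activated acid C-acylates the very acidic dioxanedione to give 2, and heating 2 with tert-butanol opens the ring with loss of acetone and CO2 (acylation–alcoholysis route to β-keto esters); aryl benzyl ethers are inert to both stages.

Step 2
Reactants: 4 [3,4-bis(benzyloxy)phenyl]acetic acid
Product: 7 1-Ar-3-bromopropan-2-one, via acid chloride 5 (not isolated), via diazomethyl ketone 6 (not isolated)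
Conditions: (COCl)2, DMF (cat.), CH2Cl2, 0 °C→rt; CH2N2, Et2O, 0 °C; 48% aq. HBr, 0 °C
Reagents that add atoms: diazomethane C=[N+]=[N-]; hydrogen bromide Br
Why: The acid chloride acylates diazomethane (first half of an Arndt–Eistert sequence) and the diazomethyl ketone is protonated on carbon by HBr and displaced by bromide with loss of N2, so bromine enters only at the terminal carbon and the benzylic methylene stays free.

Step 3
Reactants: 3 tert-butyl 3-Ar-3-oxopropanoate; 7 1-Ar-3-bromopropan-2-one
Product: 8 tert-butyl 2-(3,4-bis(benzyloxy)benzoyl)-5-Ar-4-oxopentanoate (racemic)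
Conditions: K2CO3, acetone, rt
Reagents that add atoms: none
Why: SN2 C-alkylation of the β-keto ester enolate by a primary α-bromo ketone (acetoacetic ester alkylation); carbonate is too weak to start Favorskii chemistry of 7, and the new centre is of no consequence because it becomes stereolabile in 10.

Step 4
Reactants: 8 tert-butyl 2-(3,4-bis(benzyloxy)benzoyl)-5-Ar-4-oxopentanoate
Product: 10 tert-butyl 2,3-Ar2-4-oxocyclopent-2-ene-1-carboxylate (racemic), via aldol adduct 9 (not isolated)
Conditions: KOt-Bu, t-BuOH–THF, 0 °C→rt; AcOH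
Reagents that add atoms: none
Why: Intramolecular aldol condensation of a 1,4-diketone (the usual cyclopentenone closure): the benzylic ketone enolate adds to the aroyl carbonyl to give 9, which loses water by E1cB to the conjugated enone; tert-butoxide is not nucleophilic enough for retro-Claisen cleavage and the tert-butyl ester resists Dieckmann attack.

Step 5
Reactants: 10 tert-butyl 2,3-Ar2-4-oxocyclopent-2-ene-1-carboxylate (racemic)
Product: 12 tert-butyl (1S,2R,3S)-2,3-Ar2-4-oxocyclopentane-1-carboxylate, via all-cis ketone 11 (not isolated)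
Conditions: Cu(OAc)2·H2O (5 mol %), DTBM-SEGPHOS (5.5 mol %, as the single enantiomer required for 12), (EtO)2MeSiH, t-BuOH, NaOt-Bu (10 mol %), PhMe, 0 °C→rt; then DBU (0.2 equiv), CH2Cl2, rt
Reagents that add atoms: none
Why: Proposed new method: a ligated monovalent copper hydride adds hydride to the β-carbon (C2) of the enone and tert-butanol protonates the copper enolate; the bulky reagent should approach anti to the neighbouring tert-butoxycarbonyl group, so each enantiomer of 10 is reduced on its ester-free face to give the cis ester/aryl pair, and because the hydrogen at C1 of 10 (α to the ester and vinylogous to the ketone) exchanges rapidly with catalytic alkoxide, the chiral ligand can draw the whole racemate through the matched (1S)-enantiomer (dynamic kinetic resolution), fixing C2 as R and C1 as S; DBU then equilibrates the α-aryl centre so that 11 passes to the trans-diaryl ketone 12; the closest known reaction type is the copper hydride-catalysed asymmetric conjugate reduction of β-substituted cyclopentenones, including its dynamic kinetic resolution variant with base-labile centres, which has not been shown on tetrasubstituted 2,3-diaryl enones.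

Step 6
Reactants: 12 tert-butyl (1S,2R,3S)-2,3-Ar2-4-oxocyclopentane-1-carboxylate
Product: 13 tert-butyl (1R,2R,3S)-2,3-Ar2-5-(hydroxymethylidene)-4-oxocyclopentane-1-carboxylate
Conditions: NaH, HCO2Et, EtOH (cat.), THF, 0 °C→rt; aq. HCl to pH 4
Reagents that add atoms: ethyl formate CCOC=O
Why: Crossed Claisen formylation under equilibrating conditions: only the methylene α-carbon can give a β-keto aldehyde that is held as its enolate, so acylation at the aryl-bearing α-carbon reverts; that centre stays in its stable trans arrangement, and the ester α-hydrogen, far less acidic than the ketone hydrogens, should not exchange at this temperature (the descriptor at C1 changes only because priorities change).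

Step 7
Reactants: 13 tert-butyl (1R,2R,3S)-2,3-Ar2-5-(hydroxymethylidene)-4-oxocyclopentane-1-carboxylate
Product: 14 tert-butyl (1R,2R,3S)-2,3-Ar2-5-diazo-4-oxocyclopentane-1-carboxylate
Conditions: 4-AcNHC6H4SO2N3, Et3N, MeCN, 0 °C→rt
Reagents that add atoms: 4-acetamidobenzenesulfonyl azide CC(=O)Nc1ccc(cc1)S(=O)(=O)N=[N+]=[N-]
Why: Regitz deformylative diazo transfer: the enolate of 13 adds to the sulfonyl azide and the adduct fragments to the α-diazo ketone and the N-formyl sulfonamide; triethylamine is too weak to touch the ester-bearing centre.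

Step 8
Reactants: 15 (2R)-3-(3,4-dihydroxyphenyl)-2-hydroxypropanoic acid (danshensu)
Product: 16 benzyl (2R)-3-Ar-2-hydroxypropanoate
Conditions: BnBr, K2CO3, DMF, rt, Ar
Reagents that add atoms: benzyl bromide BrCc1ccccc1
Why: Williamson O-alkylation of the two phenoxides and SN2 esterification of the carboxylate; potassium carbonate does not ionise the secondary alcohol, which stays free, and the stereocentre is not involved.

Step 9
Reactants: 14 tert-butyl (1R,2R,3S)-2,3-Ar2-5-diazo-4-oxocyclopentane-1-carboxylate; 16 benzyl (2R)-3-Ar-2-hydroxypropanoate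
Product: 19 1-[(2R)-1-(benzyloxy)-3-Ar-1-oxopropan-2-yl] 2-tert-butyl (1R,2R,3R,4R)-3,4-Ar2-cyclobutane-1,2-dicarboxylate, via ketene 17 (not isolated), via ester enol 18 (not isolated)
Conditions: hν (365 nm), 16 (2.5 equiv), PhMe (0.02 M), 4 Å MS, 0 °C
Reagents that add atoms: none
Why: Excitation of the cyclic α-diazo ketone, which is locked s-cis, expels N2 with concerted 1,2-shift of the aryl-bearing α-carbon from the carbonyl carbon to the diazo carbon (photochemical Wolff rearrangement), so the new ring bond forms with retention at the migrating centre and free-carbene side reactions are not expected. The four-membered ring is closed by ring contraction (five to four), not by an end-to-end cyclisation, the strain being paid for by loss of N2, and the immediate product is the cyclobutylidene ketene 17. The alcohol 16 adds to the ketene carbonyl in the plane of the ring to give the ester enol 18, which forms the ester C–O bond; the closest known reaction type is the photochemical ring contraction of 2-diazocycloalkanones with capture of the ketene by an alcohol. The one new stereocentre, the ester-bearing ring carbon, is set when 18 is protonated on carbon: the proton should enter anti to the aryl on the migrated carbon, the larger of the two flanking groups (conformational A values of about 2.8 kcal/mol for aryl against about 1.2 for alkoxycarbonyl), which places the new ester cis to that aryl and trans to the tert-butyl ester. This epimer should also be the more stable one, since it avoids a cis vicinal diester and an all-cis 1,2,3 array, so no later drift away from it is expected. The three existing ring centres are untouched (retention at the migrating carbon, no base present) and the (R)-centre of 16 is a spectator. The step needs facial selectivity in this protonation and efficient capture of 17 by a hindered α-hydroxy ester; excess 16, high dilution and low temperature serve both. Product derived from any residual antipode of 14 is a diastereomer of 19 and is removed here by chromatography.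

Step 10
Reactants: 19 1-[(2R)-1-(benzyloxy)-3-Ar-1-oxopropan-2-yl] 2-tert-butyl (1R,2R,3R,4R)-3,4-Ar2-cyclobutane-1,2-dicarboxylate
Product: 20 (1R,2R,3R,4R)-2-({[(2R)-1-(benzyloxy)-3-Ar-1-oxopropan-2-yl]oxy}carbonyl)-3,4-Ar2-cyclobutane-1-carboxylic acid
Conditions: CF3CO2H–CH2Cl2 (1:4), 0 °C→rt
Reagents that add atoms: none
Why: Acidolysis of the tert-butyl ester by alkyl–oxygen cleavage with loss of isobutene; the benzyl ester, the secondary alkyl ester and the aryl benzyl ethers are stable to cold dilute trifluoroacetic acid, and no base is present that could epimerise the ring or the side chain.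

Step 11
Reactants: 21 L-DOPA, (2S)-2-amino-3-(3,4-dihydroxyphenyl)propanoic acid
Product: 22 (2S)-3-(3,4-dihydroxyphenyl)-2-hydroxypropanoic acid
Conditions: NaNO2, 1 M aq. H2SO4, 0 °C→rt, Ar
Reagents that add atoms: water O
Why: Diazotisation of an α-amino acid; neighbouring-carboxylate participation (double inversion) replaces nitrogen by hydroxyl with net retention, so the (S)-configuration is kept; cold, strongly acidic medium and exclusion of air limit attack of nitrous acid on the catechol.

Step 12
Reactants: 22 (2S)-3-(3,4-dihydroxyphenyl)-2-hydroxypropanoic acid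
Product: 23 benzyl (2S)-3-Ar-2-hydroxypropanoate
Conditions: BnBr, K2CO3, DMF, rt, Ar
Reagents that add atoms: benzyl bromide BrCc1ccccc1
Why: As in step 8: Williamson O-alkylation of the phenoxides and SN2 esterification of the carboxylate, with the secondary alcohol left free and the stereocentre untouched.

Step 13
Reactants: 20 (1R,2R,3R,4R)-2-({[(2R)-1-(benzyloxy)-3-Ar-1-oxopropan-2-yl]oxy}carbonyl)-3,4-Ar2-cyclobutane-1-carboxylic acid; 23 benzyl (2S)-3-Ar-2-hydroxypropanoate
Product: 24 bis[(2R)-1-(benzyloxy)-3-Ar-1-oxopropan-2-yl] (1R,2R,3R,4R)-3,4-Ar2-cyclobutane-1,2-dicarboxylate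
Conditions: PPh3, DIAD, THF, 0 °C→rt
Reagents that add atoms: none
Why: Mitsunobu esterification: the carboxylate of 20 displaces the phosphorus-activated oxygen of 23 in an SN2 step with inversion, turning the (S)-carbinol into the (R)-ester; because the acid is never activated as an acyl donor, its α-centre cannot epimerise.

Step 14
Reactants: 24 bis[(2R)-1-(benzyloxy)-3-Ar-1-oxopropan-2-yl] (1R,2R,3R,4R)-3,4-Ar2-cyclobutane-1,2-dicarboxylate
Product: 25 bis[(1R)-1-carboxy-2-(3,4-dihydroxyphenyl)ethyl] (1R,2R,3R,4R)-3,4-bis(3,4-dihydroxyphenyl)cyclobutane-1,2-dicarboxylate (CNP0163929.1)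
Conditions: H2 (1 atm), 10% Pd/C, THF–MeOH, rt
Reagents that add atoms: none
Why: Hydrogenolysis of ten benzylic C–O bonds (eight aryl benzyl ethers, two benzyl esters) under neutral conditions; the two remaining ester links are to non-benzylic carbons and the cyclobutane C–C bonds should not be cleaved at one atmosphere, so all six stereocentres are carried through.

## Compound list

1 | 3,4-bis(benzyloxy)benzoic acid | O=C(O)c1ccc(OCc2ccccc2)c(OCc2ccccc2)c1 | starting material
2 | 5-[3,4-bis(benzyloxy)benzoyl]-2,2-dimethyl-1,3-dioxane-4,6-dione | CC1(C)OC(=O)C(C(=O)c2ccc(OCc3ccccc3)c(OCc3ccccc3)c2)C(=O)O1 | intermediate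
3 | tert-butyl 3-[3,4-bis(benzyloxy)phenyl]-3-oxopropanoate | CC(C)(C)OC(=O)CC(=O)c1ccc(OCc2ccccc2)c(OCc2ccccc2)c1 | intermediate
4 | [3,4-bis(benzyloxy)phenyl]acetic acid | O=C(O)Cc1ccc(OCc2ccccc2)c(OCc2ccccc2)c1 | starting material
5 | [3,4-bis(benzyloxy)phenyl]acetyl chloride | O=C(Cl)Cc1ccc(OCc2ccccc2)c(OCc2ccccc2)c1 | intermediate
6 | 1-[3,4-bis(benzyloxy)phenyl]-3-diazopropan-2-one | [N-]=[N+]=CC(=O)Cc1ccc(OCc2ccccc2)c(OCc2ccccc2)c1 | intermediate
7 | 1-[3,4-bis(benzyloxy)phenyl]-3-bromopropan-2-one | BrCC(=O)Cc1ccc(OCc2ccccc2)c(OCc2ccccc2)c1 | intermediate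
8 | tert-butyl 2-[3,4-bis(benzyloxy)benzoyl]-5-[3,4-bis(benzyloxy)phenyl]-4-oxopentanoate (racemic) | CC(C)(C)OC(=O)C(CC(=O)Cc1ccc(OCc2ccccc2)c(OCc2ccccc2)c1)C(=O)c1ccc(OCc2ccccc2)c(OCc2ccccc2)c1 | intermediate
9 | tert-butyl 2,3-bis[3,4-bis(benzyloxy)phenyl]-2-hydroxy-4-oxocyclopentane-1-carboxylate (aldol adduct, mixture of stereoisomers) | CC(C)(C)OC(=O)C1CC(=O)C(c2ccc(OCc3ccccc3)c(OCc3ccccc3)c2)C1(O)c1ccc(OCc2ccccc2)c(OCc2ccccc2)c1 | intermediate
10 | tert-butyl 2,3-bis[3,4-bis(benzyloxy)phenyl]-4-oxocyclopent-2-ene-1-carboxylate (racemic, C1 stereolabile) | CC(C)(C)OC(=O)C1CC(=O)C(c2ccc(OCc3ccccc3)c(OCc3ccccc3)c2)=C1c1ccc(OCc2ccccc2)c(OCc2ccccc2)c1 | intermediate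
11 | tert-butyl (1S,2R,3R)-2,3-bis[3,4-bis(benzyloxy)phenyl]-4-oxocyclopentane-1-carboxylate (all-cis) | C1[C@H](C(=O)OC(C)(C)C)[C@H](c2ccc(OCc3ccccc3)c(OCc3ccccc3)c2)[C@H](c2ccc(OCc3ccccc3)c(OCc3ccccc3)c2)C1=O | intermediate
12 | tert-butyl (1S,2R,3S)-2,3-bis[3,4-bis(benzyloxy)phenyl]-4-oxocyclopentane-1-carboxylate | C1[C@H](C(=O)OC(C)(C)C)[C@H](c2ccc(OCc3ccccc3)c(OCc3ccccc3)c2)[C@@H](c2ccc(OCc3ccccc3)c(OCc3ccccc3)c2)C1=O | intermediate
13 | tert-butyl (1R,2R,3S)-2,3-bis[3,4-bis(benzyloxy)phenyl]-5-(hydroxymethylidene)-4-oxocyclopentane-1-carboxylate | OC=C1[C@H](C(=O)OC(C)(C)C)[C@H](c2ccc(OCc3ccccc3)c(OCc3ccccc3)c2)[C@@H](c2ccc(OCc3ccccc3)c(OCc3ccccc3)c2)C1=O | intermediate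
14 | tert-butyl (1R,2R,3S)-2,3-bis[3,4-bis(benzyloxy)phenyl]-5-diazo-4-oxocyclopentane-1-carboxylate | [N-]=[N+]=C1[C@H](C(=O)OC(C)(C)C)[C@H](c2ccc(OCc3ccccc3)c(OCc3ccccc3)c2)[C@@H](c2ccc(OCc3ccccc3)c(OCc3ccccc3)c2)C1=O | intermediate
15 | (2R)-3-(3,4-dihydroxyphenyl)-2-hydroxypropanoic acid (danshensu) | O[C@H](Cc1ccc(O)c(O)c1)C(=O)O | starting material
16 | benzyl (2R)-3-[3,4-bis(benzyloxy)phenyl]-2-hydroxypropanoate | O[C@H](Cc1ccc(OCc2ccccc2)c(OCc2ccccc2)c1)C(=O)OCc1ccccc1 | intermediate
17 | tert-butyl (1R,2R,3S)-2,3-bis[3,4-bis(benzyloxy)phenyl]-4-(oxomethylidene)cyclobutane-1-carboxylate (ketene) | O=C=C1[C@H](C(=O)OC(C)(C)C)[C@H](c2ccc(OCc3ccccc3)c(OCc3ccccc3)c2)[C@H]1c1ccc(OCc2ccccc2)c(OCc2ccccc2)c1 | intermediate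
18 | tert-butyl (1R,2R,3S)-4-[{[(2R)-1-(benzyloxy)-3-[3,4-bis(benzyloxy)phenyl]-1-oxopropan-2-yl]oxy}(hydroxy)methylidene]-2,3-bis[3,4-bis(benzyloxy)phenyl]cyclobutane-1-carboxylate (ester enol) | OC(O[C@H](Cc2ccc(OCc3ccccc3)c(OCc3ccccc3)c2)C(=O)OCc2ccccc2)=C1[C@H](C(=O)OC(C)(C)C)[C@H](c2ccc(OCc3ccccc3)c(OCc3ccccc3)c2)[C@H]1c1ccc(OCc2ccccc2)c(OCc2ccccc2)c1 | intermediate
19 | 1-[(2R)-1-(benzyloxy)-3-[3,4-bis(benzyloxy)phenyl]-1-oxopropan-2-yl] 2-tert-butyl (1R,2R,3R,4R)-3,4-bis[3,4-bis(benzyloxy)phenyl]cyclobutane-1,2-dicarboxylate | O=C(O[C@H](Cc1ccc(OCc2ccccc2)c(OCc2ccccc2)c1)C(=O)OCc1ccccc1)[C@H]1[C@H](C(=O)OC(C)(C)C)[C@H](c2ccc(OCc3ccccc3)c(OCc3ccccc3)c2)[C@H]1c1ccc(OCc2ccccc2)c(OCc2ccccc2)c1 | intermediate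
20 | (1R,2R,3R,4R)-2-({[(2R)-1-(benzyloxy)-3-[3,4-bis(benzyloxy)phenyl]-1-oxopropan-2-yl]oxy}carbonyl)-3,4-bis[3,4-bis(benzyloxy)phenyl]cyclobutane-1-carboxylic acid | O=C(O[C@H](Cc1ccc(OCc2ccccc2)c(OCc2ccccc2)c1)C(=O)OCc1ccccc1)[C@H]1[C@H](C(=O)O)[C@H](c2ccc(OCc3ccccc3)c(OCc3ccccc3)c2)[C@H]1c1ccc(OCc2ccccc2)c(OCc2ccccc2)c1 | intermediate
21 | L-DOPA, (2S)-2-amino-3-(3,4-dihydroxyphenyl)propanoic acid | N[C@@H](Cc1ccc(O)c(O)c1)C(=O)O | starting material
22 | (2S)-3-(3,4-dihydroxyphenyl)-2-hydroxypropanoic acid | O[C@@H](Cc1ccc(O)c(O)c1)C(=O)O | intermediate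
23 | benzyl (2S)-3-[3,4-bis(benzyloxy)phenyl]-2-hydroxypropanoate | O[C@@H](Cc1ccc(OCc2ccccc2)c(OCc2ccccc2)c1)C(=O)OCc1ccccc1 | intermediate
24 | bis[(2R)-1-(benzyloxy)-3-[3,4-bis(benzyloxy)phenyl]-1-oxopropan-2-yl] (1R,2R,3R,4R)-3,4-bis[3,4-bis(benzyloxy)phenyl]cyclobutane-1,2-dicarboxylate | O=C(O[C@H](Cc1ccc(OCc2ccccc2)c(OCc2ccccc2)c1)C(=O)OCc1ccccc1)[C@H]1[C@H](C(=O)O[C@H](Cc2ccc(OCc3ccccc3)c(OCc3ccccc3)c2)C(=O)OCc2ccccc2)[C@H](c2ccc(OCc3ccccc3)c(OCc3ccccc3)c2)[C@H]1c1ccc(OCc2ccccc2)c(OCc2ccccc2)c1 | intermediate
25 | bis[(1R)-1-carboxy-2-(3,4-dihydroxyphenyl)ethyl] (1R,2R,3R,4R)-3,4-bis(3,4-dihydroxyphenyl)cyclobutane-1,2-dicarboxylate (CNP0163929.1) | O=C(O[C@H](Cc1ccc(O)c(O)c1)C(=O)O)[C@H]1[C@H](C(=O)O[C@H](Cc2ccc(O)c(O)c2)C(=O)O)[C@H](c2ccc(O)c(O)c2)[C@H]1c1ccc(O)c(O)c1 | target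

## Step count and least certain steps

Total: 14 steps. Longest linear sequence: 10 steps (1 or 2, then 3, 4, 5, 6, 7, 9, 10, 13, 14).

**Step 5 (proposed new method).** Hydride transfer to a tetrasubstituted, doubly aryl-substituted enone may be slow, so that 1,2-reduction of the ketone or silylation of the dienolate takes over. The ligand's facial preference may be overridden by the substrate's own anti-to-ester bias, which would give the cis product with little enantiomeric enrichment. If the labile centre racemises more slowly than it is reduced, the process becomes a simple kinetic resolution. The fallback sets out from 10 and returns at 19. The enone is hydrogenated as the racemate over Pd/C modified with ethylenediamine, a catalyst that saturates alkenes while aryl benzyl ethers are retained. Syn addition to the face away from the ester gives 11 together with its antipode tert-butyl (1R,2S,3S)-2,3-Ar2-4-oxocyclopentane-1-carboxylate F1, and DBU converts these into 12 and its antipode tert-butyl (1R,2S,3R)-2,3-Ar2-4-oxocyclopentane-1-carboxylate F2. Steps 6 and 7 on the racemate give 13 and 14 with their antipodes tert-butyl (1S,2S,3R)-2,3-Ar2-5-(hydroxymethylidene)-4-oxocyclopentane-1-carboxylate F3 and tert-butyl (1S,2S,3R)-2,3-Ar2-5-diazo-4-oxocyclopentane-1-carboxylate F4. Ring contraction with enantiopure 16 then gives 19 and the diastereomer 1-[(2R)-1-(benzyloxy)-3-Ar-1-oxopropan-2-yl] 2-tert-butyl (1S,2S,3S,4S)-3,4-Ar2-cyclobutane-1,2-dicarboxylate F5, which are separated by chromatography or crystallisation. Half of the ring material is lost, but only known chemistry is used.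

**Step 9 (key step).** Two things can go wrong. Protonation of 18 may show poor or reversed facial selectivity if the tert-butoxycarbonyl group, helped by the aryl across the ring, shields its face more than the adjacent aryl does. Capture of 17 by the hindered, weakly nucleophilic alcohol may be slow enough for ketene dimerisation or hydration to compete. The fallback sets out from 14 and returns at 20; it replaces kinetic protonation by equilibration, which should favour the wanted epimer if the ester is the effectively larger neighbour. Irradiation of 14 with allyl alcohol in place of 16 gives 2-tert-butyl 1-(prop-2-en-1-yl) (1R,2R,3R,4R)-3,4-Ar2-cyclobutane-1,2-dicarboxylate F6 together with its epimer at the allyl ester carbon, the (1S,2R,3R,4R)-diester F7. CF3CO2H frees the other carboxyl to give (1R,2R,3R,4R)-3,4-Ar2-2-[(prop-2-en-1-yloxy)carbonyl]cyclobutane-1-carboxylic acid F8 and its (1R,2S,3R,4R)-epimer F9. Sodium prop-2-en-1-olate in allyl alcohol then equilibrates the only enolisable centre left, the allyl ester carbon (the carboxylate carbon is protected by its charge), towards the trans-diacid derivative F8. Mitsunobu coupling of F8 with 23 gives 1-[(2R)-1-(benzyloxy)-3-Ar-1-oxopropan-2-yl] 2-(prop-2-en-1-yl) (1R,2R,3R,4R)-3,4-Ar2-cyclobutane-1,2-dicarboxylate F10. Pd(PPh3)4 with morpholine removes the allyl group and, because the ring core is C2-symmetric, the acid obtained is 20.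

**Step 6.** The ester-bearing centre may epimerise (cis to trans relative to the aryl) during prolonged exposure to alkoxide, and formylation may be incomplete. The fallback sets out from 12 and returns at 14. tert-Butoxybis(dimethylamino)methane in warm toluene condenses only at the methylene α-carbon, without a strong base, to give the enaminone tert-butyl (1R,2R,3S)-2,3-Ar2-5-[(dimethylamino)methylidene]-4-oxocyclopentane-1-carboxylate F11. 4-Acetamidobenzenesulfonyl azide then transfers the diazo group by cycloaddition and cycloreversion.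

**Step 11.** Nitrous acid may oxidise or nitrosate the unprotected catechol in competition with diazotisation. The fallback sets out from 16 and returns at 23. Mitsunobu inversion of 16 with chloroacetic acid gives benzyl (2S)-3-Ar-2-[(chloroacetyl)oxy]propanoate F12, and thiourea with NaHCO3 in ethanol removes the chloroacetyl group without touching the benzyl ester. Compound 15 then serves as the source of both side chains.

**Step 13.** The phosphorus-activated lactate may eliminate to the cinnamate, and attack by the hindered cyclobutane carboxylate may be slow. The fallback sets out from 20 and returns at 24. The acid 20 is used instead as the acyl donor towards the (R)-alcohol 16 (carbodiimide with catalytic DMAP, CH2Cl2, 0 °C), which proceeds with retention at the carbinol carbon and makes no new compound. The risk then moves to the α-centre of the activated acid, so the activation must be kept cold and brief.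

## Further compounds

F1 | step 5 | tert-butyl (1R,2S,3S)-2,3-bis[3,4-bis(benzyloxy)phenyl]-4-oxocyclopentane-1-carboxylate | C1[C@@H](C(=O)OC(C)(C)C)[C@@H](c2ccc(OCc3ccccc3)c(OCc3ccccc3)c2)[C@@H](c2ccc(OCc3ccccc3)c(OCc3ccccc3)c2)C1=O
F2 | step 5 | tert-butyl (1R,2S,3R)-2,3-bis[3,4-bis(benzyloxy)phenyl]-4-oxocyclopentane-1-carboxylate | C1[C@@H](C(=O)OC(C)(C)C)[C@@H](c2ccc(OCc3ccccc3)c(OCc3ccccc3)c2)[C@H](c2ccc(OCc3ccccc3)c(OCc3ccccc3)c2)C1=O
F3 | step 5 | tert-butyl (1S,2S,3R)-2,3-bis[3,4-bis(benzyloxy)phenyl]-5-(hydroxymethylidene)-4-oxocyclopentane-1-carboxylate | OC=C1[C@@H](C(=O)OC(C)(C)C)[C@@H](c2ccc(OCc3ccccc3)c(OCc3ccccc3)c2)[C@H](c2ccc(OCc3ccccc3)c(OCc3ccccc3)c2)C1=O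
F4 | step 5 | tert-butyl (1S,2S,3R)-2,3-bis[3,4-bis(benzyloxy)phenyl]-5-diazo-4-oxocyclopentane-1-carboxylate | [N-]=[N+]=C1[C@@H](C(=O)OC(C)(C)C)[C@@H](c2ccc(OCc3ccccc3)c(OCc3ccccc3)c2)[C@H](c2ccc(OCc3ccccc3)c(OCc3ccccc3)c2)C1=O
F5 | step 5 | 1-[(2R)-1-(benzyloxy)-3-[3,4-bis(benzyloxy)phenyl]-1-oxopropan-2-yl] 2-tert-butyl (1S,2S,3S,4S)-3,4-bis[3,4-bis(benzyloxy)phenyl]cyclobutane-1,2-dicarboxylate | O=C(O[C@H](Cc1ccc(OCc2ccccc2)c(OCc2ccccc2)c1)C(=O)OCc1ccccc1)[C@@H]1[C@@H](C(=O)OC(C)(C)C)[C@@H](c2ccc(OCc3ccccc3)c(OCc3ccccc3)c2)[C@@H]1c1ccc(OCc2ccccc2)c(OCc2ccccc2)c1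
F6 | step 9 | 2-tert-butyl 1-(prop-2-en-1-yl) (1R,2R,3R,4R)-3,4-bis[3,4-bis(benzyloxy)phenyl]cyclobutane-1,2-dicarboxylate | C=CCOC(=O)[C@H]1[C@H](C(=O)OC(C)(C)C)[C@H](c2ccc(OCc3ccccc3)c(OCc3ccccc3)c2)[C@H]1c1ccc(OCc2ccccc2)c(OCc2ccccc2)c1
F7 | step 9 | 2-tert-butyl 1-(prop-2-en-1-yl) (1S,2R,3R,4R)-3,4-bis[3,4-bis(benzyloxy)phenyl]cyclobutane-1,2-dicarboxylate | C=CCOC(=O)[C@@H]1[C@H](C(=O)OC(C)(C)C)[C@H](c2ccc(OCc3ccccc3)c(OCc3ccccc3)c2)[C@H]1c1ccc(OCc2ccccc2)c(OCc2ccccc2)c1
F8 | step 9 | (1R,2R,3R,4R)-3,4-bis[3,4-bis(benzyloxy)phenyl]-2-[(prop-2-en-1-yloxy)carbonyl]cyclobutane-1-carboxylic acid | C=CCOC(=O)[C@H]1[C@H](C(=O)O)[C@H](c2ccc(OCc3ccccc3)c(OCc3ccccc3)c2)[C@H]1c1ccc(OCc2ccccc2)c(OCc2ccccc2)c1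
F9 | step 9 | (1R,2S,3R,4R)-3,4-bis[3,4-bis(benzyloxy)phenyl]-2-[(prop-2-en-1-yloxy)carbonyl]cyclobutane-1-carboxylic acid | C=CCOC(=O)[C@@H]1[C@H](C(=O)O)[C@H](c2ccc(OCc3ccccc3)c(OCc3ccccc3)c2)[C@H]1c1ccc(OCc2ccccc2)c(OCc2ccccc2)c1
F10 | step 9 | 1-[(2R)-1-(benzyloxy)-3-[3,4-bis(benzyloxy)phenyl]-1-oxopropan-2-yl] 2-(prop-2-en-1-yl) (1R,2R,3R,4R)-3,4-bis[3,4-bis(benzyloxy)phenyl]cyclobutane-1,2-dicarboxylate | C=CCOC(=O)[C@H]1[C@H](C(=O)O[C@H](Cc2ccc(OCc3ccccc3)c(OCc3ccccc3)c2)C(=O)OCc2ccccc2)[C@H](c2ccc(OCc3ccccc3)c(OCc3ccccc3)c2)[C@H]1c1ccc(OCc2ccccc2)c(OCc2ccccc2)c1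
F11 | step 6 | tert-butyl (1R,2R,3S)-2,3-bis[3,4-bis(benzyloxy)phenyl]-5-[(dimethylamino)methylidene]-4-oxocyclopentane-1-carboxylate | CN(C)C=C1[C@H](C(=O)OC(C)(C)C)[C@H](c2ccc(OCc3ccccc3)c(OCc3ccccc3)c2)[C@@H](c2ccc(OCc3ccccc3)c(OCc3ccccc3)c2)C1=O
F12 | step 11 | benzyl (2S)-3-[3,4-bis(benzyloxy)phenyl]-2-[(chloroacetyl)oxy]propanoate | ClCC(=O)O[C@@H](Cc1ccc(OCc2ccccc2)c(OCc2ccccc2)c1)C(=O)OCc1ccccc1
F0 | step 13 | none | none
A1 | alternative 1 | (1R,2R)-N1,N2-di(quinolin-8-yl)cyclobutane-1,2-dicarboxamide | O=C(Nc1cccc2cccnc12)[C@H]1[C@H](C(=O)Nc2cccc3cccnc23)CC1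
A2 | alternative 1 | 1,2-bis(benzyloxy)-4-iodobenzene | Ic1ccc(OCc2ccccc2)c(OCc2ccccc2)c1
A3 | alternative 1 | (1R,2R,3R,4R)-3,4-bis[3,4-bis(benzyloxy)phenyl]-N1,N2-di(quinolin-8-yl)cyclobutane-1,2-dicarboxamide | O=C(Nc1cccc2cccnc12)[C@H]1[C@H](C(=O)Nc2cccc3cccnc23)[C@H](c2ccc(OCc3ccccc3)c(OCc3ccccc3)c2)[C@H]1c1ccc(OCc2ccccc2)c(OCc2ccccc2)c1
A4 | alternative 2 | ethyl 2-[(2S,3S)-2,3-bis[3,4-bis(benzyloxy)phenyl]-1-(ethoxycarbonyl)cyclopropyl]-2-diazoacetate | CCOC(=O)C(=[N+]=[N-])C1(C(=O)OCC)[C@H](c2ccc(OCc3ccccc3)c(OCc3ccccc3)c2)[C@H]1c1ccc(OCc2ccccc2)c(OCc2ccccc2)c1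
A5 | alternative 2 | diethyl (3S,4S)-3,4-bis[3,4-bis(benzyloxy)phenyl]cyclobut-1-ene-1,2-dicarboxylate | CCOC(=O)C1=C(C(=O)OCC)[C@H](c2ccc(OCc3ccccc3)c(OCc3ccccc3)c2)[C@H]1c1ccc(OCc2ccccc2)c(OCc2ccccc2)c1
A6 | alternative 3 | 1,1-di-tert-butyl 4-methyl (2R,3S,4R)-2,3-bis[3,4-bis(benzyloxy)phenyl]-4-{[(trifluoromethyl)sulfonyl]oxy}butane-1,1,4-tricarboxylate | CC(C)(C)OC(=O)C(C(=O)OC(C)(C)C)[C@H](c1ccc(OCc2ccccc2)c(OCc2ccccc2)c1)[C@@H](c1ccc(OCc2ccccc2)c(OCc2ccccc2)c1)[C@@H](OS(=O)(=O)C(F)(F)F)C(=O)OC
A7 | alternative 3 | 1,1-di-tert-butyl 2-methyl (2R,3R,4S)-3,4-bis[3,4-bis(benzyloxy)phenyl]cyclobutane-1,1,2-tricarboxylate | CC(C)(C)OC(=O)C1(C(=O)OC(C)(C)C)[C@H](C(=O)OC)[C@H](c2ccc(OCc3ccccc3)c(OCc3ccccc3)c2)[C@H]1c1ccc(OCc2ccccc2)c(OCc2ccccc2)c1
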